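## Analysis of the target

The target joins two aromatic units through a three-atom enol ether. One unit is a 7-methoxy-2,2-dimethyl-2H-chromene (benzene ring A fused through C4a/C8a to pyran ring B, which holds O1, C2 and the C3=C4 double bond) bearing the side chain CH(CH3)–O at C6. The other is a 5-methylphenol (ring C) bound through its C2 to the chain O–C1'H=C2'(ring C)–C3'H2OH. There is one stereocentre, the benzylic carbon on C6, and it is (S) (O > C6 > CH3 > H). There is one stereogenic double bond, C1'=C2', and it is (Z): the ether oxygen on C1' is cis to the C3' hydroxymethyl group and trans to ring C. The stereocentre is ortho to the C7 methoxy group and para to O1, so its C–O bond ionises with traces of acid to a doubly donor-stabilised benzylic cation. It therefore has to enter with its oxygen already attached and must never be a site of substitution. The enol ether is acid-labile, the free phenol ortho to C2' would close onto C1' under acid to a 2-alkoxy-2,3-dihydrobenzofuran, and the styrene-like C3=C4 bond excludes hydrogenolysis and electrophilic oxidants late in the route. The (Z) geometry is the opposite of what push–pull chemistry (β-alkoxyacrylates, β-alkoxyenals) delivers. The feature the route exploits is that the chain O–C1'H=C2'(Ar)–C3'H2–OH is a constitutional isomer of a 2-aryl-2-(alkoxymethyl)oxirane, in which C2' and C3' form the ring with the later hydroxyl oxygen and C1' is a plain OCH2 carbon.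

## Retrosynthetic reasoning

**17 ⇒ 16.** Only the ring C phenol is released from its silyl ether; no skeletal bond is cut. The phenol must stay masked until the end, because as a phenoxide it would attack the oxirane of the precursor. Fluoride is the only deprotection in the route, and the enol ether, the benzylic ether and the chromene all tolerate it.

**16 ⇒ 15 (key disconnection).** The C1'=C2' π bond and the C3'–OH group are traced back to oxirane 15, in which the oxygen bridges C2' and C3' and C1' is a saturated OCH2 carbon. In the forward sense C2'–O and one C1'–H are broken and C1'=C2' is formed. The cut is placed here, and not at C1'–O or C2'–aryl, because convergent enol ether constructions must fight the push–pull geometric preference. A base-induced syn-elimination of an oxirane instead fixes the geometry in a compact cyclic transition state in which the ether oxygen avoids the aryl group. The gain is a precursor with no double bond in the chain, no free hydroxyl group and no stereochemical demand at the oxirane carbon (both epimers converge). The forward reaction must remove one OCH2 proton, open the oxirane toward C2' and leave the benzylic methine alone.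

**15 ⇒ 8 + 13.** The O–C1' bond is cut to the alkoxide of alcohol 8 and dichlorohydrin 13, which closes under the same base to chloromethyl oxirane 14. The stereocentre enters as the nucleophilic oxygen and is never the site of substitution, so its configuration is retained by construction. Direct chloride displacement on 14 and oxirane opening at CH2 followed by reclosure lead to the same 15, so regiochemistry is not an issue.

**13 ⇒ 10 + 11.** The C2'–ring C bond is cut to aryl Grignard reagent 12 and the symmetrical C3 ketone 11. Ketone 11 is thus the linchpin that receives ring C, the chiral alkoxide and the later hydroxyl oxygen. Bromide 10 is the silyl ether of commercial phenol 9.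

**8 ⇒ 7.** The stereocentre is set by enantioselective reduction of the aryl methyl ketone 7 under non-acidic conditions; the C–H bond is formed while the oxygen stays on carbon.

**7 ⇒ 5 (via 6).** The C6–acetyl bond is cut to aryllithium 6, made from bromide 5. This avoids Friedel–Crafts acylation of the acid-sensitive chromene, and the bromine fixes the position.

**5 ⇒ 1 + 2.** Ring B is cut at C4–C4a and O1–C2. Phenol 1 and enal 2 are joined at the carbon ortho to the hydroxyl group, and the ortho-quinone methide 4 closes the O1–C2 bond by oxa-6π electrocyclisation. The bromine of 1 is para to the hydroxyl group, where the acetyl group must later stand.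

## Alternatives that were turned down

**Alternative 1:** (the textbook route) Cut C1'–O by conjugate addition and C2'–ring C by cross-coupling.
- Forward: alcohol 8 is added to a propiolate ester to give the (E)-β-alkoxyacrylate A1. Iodination–elimination gives the α-iodoacrylate A2. A Suzuki coupling installs ring C, and hydride reduction of the ester gives the allylic alcohol.
- Why turned down: in A1 and A2 the alkoxy group lies anti to the ester across the double bond (the push–pull arrangement), iodine enters cis to the alkoxy group, and the coupling goes with retention. The aryl group thus ends cis to the ether oxygen, and the sequence ends at A3, the (E) isomer of 17. Correction would need a photochemical E/Z isomerisation next to a 2H-chromene, which itself ring-opens on irradiation. The sequence also needs at least four steps from 8, against three in the chosen route.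

**Alternative 2:** Cut C2'–ring C last, by syn-hydroarylation of an ynol ether.
- Forward: alcohol 8 is converted (dichlorovinyl ether, elimination, hydroxymethylation of the lithium acetylide) into alkynyl ether A4. An arylmetal is then added across the triple bond with the aryl at C2' and hydrogen at C1' on the same face, which gives (Z).
- Why turned down: A4 is a secondary benzylic alkynyl ether on a ring with two oxygen donors. Such ethers lose ketene by retro-ene elimination or rearrange sigmatropically on mild warming, and the incipient benzylic cation makes both easier here. The free propargylic oxygen would also steer the arylmetal into a chelated anti-addition, which gives the (E) isomer. Two uncertain steps would follow each other on the most valuable intermediate.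

**Alternative 3:** Lock the geometry in a ring and cut the benzylic C–H bond.
- Forward: in the 4H-1,3-dioxine A5 the ketal carbon is the future stereocentre, O1 the enol oxygen and C4 the future C3', so the ring forces the ether oxygen and C3' to be cis. An aluminium hydride coordinates the more basic alkyl oxygen O3, cleaves the ketal C–O3 bond and delivers hydride to the ketal carbon, giving the (Z)-enol ether and the primary alcohol at once.
- Why turned down: the stereocentre would form by hydride attack on a planar oxocarbenium ion stabilised by O1 and both ring A oxygens. A5 has no element to tell its faces apart, and an enantioenriched ketal centre would not be transferred through so loose an ion pair. Cleavage of the C–O1 bond (enolate as leaving group) also competes. A5 further needs a dioxanone, an enol triflate and a cross-coupling, more steps than the whole chosen endgame.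

Key step: step 7

Assumption: ketone 7 follows the facial preference that RuCl[(S,S)-TsDPEN](p-cymene) shows for simple aryl methyl ketones, so that the (S,S) catalyst gives the (S) carbinol.

## Route

Step 1
Reactants: 1 4-bromo-3-methoxyphenol; 2 3-methylbut-2-enal
Product: 5 6-bromo-7-methoxy-2,2-dimethyl-2H-chromene, via benzodioxaborinine 3 (not isolated), via ortho-quinone methide 4 (not isolated)
Conditions: PhB(OH)2 (1.0 equiv), AcOH (cat.), toluene, reflux, Dean–Stark
Reagents that add atoms: none
Why: The boronic acid templates ortho-specific hydroxyalkylation of 1 by 2 to give 3, which fragments on heating to the ortho-quinone methide 4; oxa-6π electrocyclisation of 4 closes the O1–C2 bond of ring B (chromene synthesis from a phenol and an enal). Of the two carbons ortho to the hydroxyl group, the one para to the methoxy group should react, because the other is flanked by OH and OMe.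

Step 2
Reactants: 5 6-bromo-7-methoxy-2,2-dimethyl-2H-chromene
Product: 7 1-(7-methoxy-2,2-dimethyl-2H-chromen-6-yl)ethan-1-one (encecalin), via aryllithium 6 (not isolated)
Conditions: n-BuLi (1.05 equiv), THF, −78 °C; then N-methoxy-N-methylacetamide, −78 to 0 °C; H2O
Reagents that add atoms: N-methoxy-N-methylacetamide, CC(=O)N(C)OC
Why: Bromine–lithium exchange gives 6, which adds once to the Weinreb amide; the chelated tetrahedral adduct survives until the aqueous quench, so no tertiary alcohol should form. The chromene never meets a Lewis acid, and the bromine fixes the acetyl group at C6.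

Step 3
Reactants: 7 1-(7-methoxy-2,2-dimethyl-2H-chromen-6-yl)ethan-1-one
Product: 8 (1S)-1-(7-methoxy-2,2-dimethyl-2H-chromen-6-yl)ethan-1-ol ((S)-encecalol)
Conditions: RuCl[(S,S)-TsDPEN](p-cymene) (1 mol %), HCO2Na (5 equiv), H2O/i-PrOH 1:1, 40 °C
Reagents that add atoms: none
Why: Noyori–Ikariya asymmetric transfer hydrogenation: the ruthenium hydride and the ligand NH deliver hydride and proton to the ketone in a six-membered outer-sphere transition state with the arene of 7 next to the p-cymene ligand, which with the (S,S) ligand should give the (S) carbinol as for acetophenone. The formate medium stays neutral to basic, so the ionisable benzylic alcohol sees no acid, and this catalyst type does not reduce the C3=C4 bond.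

Step 4
Reactants: 9 2-bromo-5-methylphenol
Product: 10 (2-bromo-5-methylphenoxy)tri(propan-2-yl)silane
Conditions: i-Pr3SiCl, imidazole, DMF, 40 °C
Reagents that add atoms: chlorotri(propan-2-yl)silane, CC(C)[Si](Cl)(C(C)C)C(C)C
Why: Standard silylation of a phenol. The bulky triisopropylsilyl group is chosen because it resists the alkoxide and amide bases of steps 6 and 7, migrates slowly from oxygen to carbon in the arylmetal, and is removed by fluoride without acid.

Step 5
Reactants: 10 (2-bromo-5-methylphenoxy)tri(propan-2-yl)silane; 11 1,3-dichloropropan-2-one
Product: 13 1,3-dichloro-2-{4-methyl-2-[tri(propan-2-yl)silyloxy]phenyl}propan-2-ol, via arylmagnesium bromide 12 (not isolated)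
Conditions: Mg turnings (I2-activated), THF, 50 °C; then addition to 11 (1.2 equiv), THF, −40 to 0 °C; H2O
Reagents that add atoms: none
Why: Grignard formation and 1,2-addition to the very electrophilic ketone 11, the standard entry to 2-aryl-1,3-dichloropropan-2-ols. Low temperature and inverse addition favour addition over enolisation of 11.

Step 6
Reactants: 8 (1S)-1-(7-methoxy-2,2-dimethyl-2H-chromen-6-yl)ethan-1-ol; 13 1,3-dichloro-2-{4-methyl-2-[tri(propan-2-yl)silyloxy]phenyl}propan-2-ol
Product: 15 2-{[(1S)-1-(7-methoxy-2,2-dimethyl-2H-chromen-6-yl)ethoxy]methyl}-2-{4-methyl-2-[tri(propan-2-yl)silyloxy]phenyl}oxirane (both epimers at the oxirane carbon), via chloromethyl oxirane 14 (not isolated)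
Conditions: NaH (2.5 equiv), n-Bu4NI (10 mol %), THF/DMF 5:1, 0 to 40 °C; 13 used in 1.3-fold excess
Reagents that add atoms: none
Why: NaH turns 13 into 14 by 3-exo-tet closure of the chlorohydrin alkoxide and turns 8 into its alkoxide, which substitutes at the primary carbon of 14 (Williamson ether synthesis of the epichlorohydrin type); direct chloride displacement and oxirane opening/reclosure give the same 15. The stereocentre of 8 reacts only through oxygen and is retained; the oxirane carbon forms as both epimers, which does not matter because step 7 destroys it.

Step 7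
Reactants: 15 2-{[(1S)-1-(7-methoxy-2,2-dimethyl-2H-chromen-6-yl)ethoxy]methyl}-2-{4-methyl-2-[tri(propan-2-yl)silyloxy]phenyl}oxirane
Product: 16 (2Z)-3-[(1S)-1-(7-methoxy-2,2-dimethyl-2H-chromen-6-yl)ethoxy]-2-{4-methyl-2-[tri(propan-2-yl)silyloxy]phenyl}prop-2-en-1-ol
Conditions: LiN(i-Pr)2 (3 equiv, commercial solution), THF, −30 °C to rt; pH 7 phosphate buffer
Reagents that add atoms: none
Why: LiN(i-Pr)2 binds the oxirane oxygen of 15 and removes one OCH2 proton through a six-membered syn transition state while the benzylic C2'–O bond of the oxirane breaks, giving the lithium alkoxide of 16 directly; this is the lithium amide isomerisation of an epoxide to an allylic alcohol, in the variant that turns an alkoxymethyl oxirane into a 3-alkoxyallyl alcohol. The OCH2 hydrogens are the only ones β to the oxirane oxygen, because the oxirane carbon is quaternary and ring C offers none, so the substrate fixes the regiochemistry. No ring is closed and no stereocentre is created; the oxirane ring is opened and its stereocentre destroyed, so both epimers of 15 converge on one product. The geometry is decided in the eclipsed transition state: the alkoxy group on the carbon that loses the proton must eclipse either the tied-back oxirane CH2 or the ortho-silyloxyaryl group, and it should take the side of the small CH2, which places the ether oxygen cis to C3' and trans to ring C, that is (Z). The same preference holds in the product, where an alkoxy group cis to the twisted ortho-substituted aryl ring would be strained. The further selectivity needed is for the OCH2 protons over the benzylic methine of the encecalyl ether; that methine is tertiary, sits on a ring with two oxygen donors and should not be removed by a lithium amide without potassium alkoxide activation at or below room temperature, so the (S) centre should stay intact. The aryl silyl ether and the chromene are inert to the amide base, and the neutral work-up releases 16 without contact with acid.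

Step 8
Reactants: 16 (2Z)-3-[(1S)-1-(7-methoxy-2,2-dimethyl-2H-chromen-6-yl)ethoxy]-2-{4-methyl-2-[tri(propan-2-yl)silyloxy]phenyl}prop-2-en-1-ol
Product: 17 2-{(1Z)-3-hydroxy-1-[(1S)-1-(7-methoxy-2,2-dimethyl-2H-chromen-6-yl)ethoxy]prop-1-en-2-yl}-5-methylphenol (the target)
Conditions: n-Bu4NF (1.2 equiv), THF, 0 °C; pH 7 phosphate buffer; chromatography on Et3N-deactivated silica
Reagents that add atoms: none
Why: Fluoride cleaves the aryl O–Si bond at 0 °C and the buffer protonates the phenoxide (fluoride desilylation). No acid is used, so the enol ether, the benzylic ether and the chromene should survive, and the (S) and (Z) elements are kept.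

## Compound list

1 | 4-bromo-3-methoxyphenol | COc1cc(O)ccc1Br | starting material
2 | 3-methylbut-2-enal | CC(C)=CC=O | starting material
3 | 6-bromo-7-methoxy-4-(2-methylprop-1-en-1-yl)-2-phenyl-4H-1,3,2-benzodioxaborinine (racemic) | COc1cc2OB(c3ccccc3)OC(C=C(C)C)c2cc1Br | intermediate
4 | 4-bromo-3-methoxy-6-(3-methylbut-2-en-1-ylidene)cyclohexa-2,4-dien-1-one (ortho-quinone methide) | O=C1C=C(OC)C(Br)=CC1=CC=C(C)C | intermediate
5 | 6-bromo-7-methoxy-2,2-dimethyl-2H-chromene | COc1cc2OC(C)(C)C=Cc2cc1Br | intermediate
6 | (7-methoxy-2,2-dimethyl-2H-chromen-6-yl)lithium | COc1cc2OC(C)(C)C=Cc2cc1[Li] | intermediate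
7 | 1-(7-methoxy-2,2-dimethyl-2H-chromen-6-yl)ethan-1-one (encecalin) | COc1cc2OC(C)(C)C=Cc2cc1C(C)=O | intermediate
8 | (1S)-1-(7-methoxy-2,2-dimethyl-2H-chromen-6-yl)ethan-1-ol | COc1cc2c(cc1[C@H](C)O)C=CC(C)(C)O2 | intermediate
9 | 2-bromo-5-methylphenol | Cc1ccc(Br)c(O)c1 | starting material
10 | (2-bromo-5-methylphenoxy)tri(propan-2-yl)silane | Cc1ccc(Br)c(O[Si](C(C)C)(C(C)C)C(C)C)c1 | intermediate
11 | 1,3-dichloropropan-2-one | ClCC(=O)CCl | starting material
12 | {4-methyl-2-[tri(propan-2-yl)silyloxy]phenyl}magnesium bromide | Cc1ccc([Mg]Br)c(O[Si](C(C)C)(C(C)C)C(C)C)c1 | intermediate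
13 | 1,3-dichloro-2-{4-methyl-2-[tri(propan-2-yl)silyloxy]phenyl}propan-2-ol | Cc1ccc(C(O)(CCl)CCl)c(O[Si](C(C)C)(C(C)C)C(C)C)c1 | intermediate
14 | 2-(chloromethyl)-2-{4-methyl-2-[tri(propan-2-yl)silyloxy]phenyl}oxirane (racemic) | Cc1ccc(C2(CCl)CO2)c(O[Si](C(C)C)(C(C)C)C(C)C)c1 | intermediate
15 | 2-{[(1S)-1-(7-methoxy-2,2-dimethyl-2H-chromen-6-yl)ethoxy]methyl}-2-{4-methyl-2-[tri(propan-2-yl)silyloxy]phenyl}oxirane (both epimers at the oxirane carbon) | COc1cc2c(cc1[C@H](C)OCC1(CO1)c1ccc(C)cc1O[Si](C(C)C)(C(C)C)C(C)C)C=CC(C)(C)O2 | intermediate
16 | (2Z)-3-[(1S)-1-(7-methoxy-2,2-dimethyl-2H-chromen-6-yl)ethoxy]-2-{4-methyl-2-[tri(propan-2-yl)silyloxy]phenyl}prop-2-en-1-ol | COc1cc2c(cc1[C@H](C)O/C=C(\CO)c1ccc(C)cc1O[Si](C(C)C)(C(C)C)C(C)C)C=CC(C)(C)O2 | intermediate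
17 | 2-{(1Z)-3-hydroxy-1-[(1S)-1-(7-methoxy-2,2-dimethyl-2H-chromen-6-yl)ethoxy]prop-1-en-2-yl}-5-methylphenol | COc1cc2c(cc1[C@H](C)O/C=C(\CO)c1ccc(C)cc1O)C=CC(C)(C)O2 | target

## Step count and least certain steps

Total step count: 8. Longest linear sequence: 6 steps (1, 2, 3, 6, 7, 8).

**Step 7 (key step).** The most likely failure is competing deprotonation at the benzylic methine of the encecalyl ether, either directed by lithium bound to the ether oxygen or because the OCH2 elimination is slow at the hindered quaternary oxirane carbon. This would erode the (S) centre or start an intramolecular attack on the oxirane. A second possible failure is incomplete geometric control, if the aryl group and the oxirane CH2 are not differentiated as strongly as expected. The fallback sets out from 8 and 10 and returns at 17; it forms the C1'–O bond by a stereoretentive cross-coupling instead of an elimination. Bromide 10 is converted into Grignard reagent 12 as in step 5 and added to prop-2-yn-1-ol (CuI cat., THF, reflux). This anti-carbomagnesiation runs through a five-membered alkoxide chelate, and an I2 quench of the alkenylmagnesium gives (2Z)-3-iodo-2-{4-methyl-2-[tri(propan-2-yl)silyloxy]phenyl}prop-2-en-1-ol F1, with iodine cis to the hydroxymethyl group. Silylation (t-BuMe2SiCl, imidazole) gives tert-butyl{[(2Z)-3-iodo-2-{4-methyl-2-[tri(propan-2-yl)silyloxy]phenyl}prop-2-en-1-yl]oxy}dimethylsilane F2. Coupling of F2 with 8 (CuI, 3,4,7,8-tetramethyl-1,10-phenanthroline, Cs2CO3, toluene, 80 °C) should proceed with retention at the alkene and at the carbinol carbon to give the bis-silyl ether of the target F3. n-Bu4NF then removes both silyl groups and gives 17.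

**Step 6.** Silyl transfer from the phenol oxygen to the transient tertiary alkoxide (a six-membered transition state) could compete with oxirane closure and free a phenoxide that cyclises onto the chloromethyl group. A second alkoxide could open the oxirane of the product, and substitution at the neopentyl-type carbon could be slow. The fallback sets out from 10 and 8 and returns at 15; it uses a sulfonate that reacts by direct displacement at 0 °C and never passes through a tertiary alkoxide. Grignard reagent 12 and prop-2-yn-1-ol (CuI cat., THF, reflux; H2O) give 2-{4-methyl-2-[tri(propan-2-yl)silyloxy]phenyl}prop-2-en-1-ol F4. Epoxidation (m-CPBA, NaHCO3, CH2Cl2, 0 °C) gives (2-{4-methyl-2-[tri(propan-2-yl)silyloxy]phenyl}oxiran-2-yl)methanol F5. Sulfonylation (3-nitrobenzenesulfonyl chloride, Et3N, CH2Cl2, −20 °C) gives (2-{4-methyl-2-[tri(propan-2-yl)silyloxy]phenyl}oxiran-2-yl)methyl 3-nitrobenzenesulfonate F6, which the sodium alkoxide of 8 (NaH, THF, 0 °C) converts into 15.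

**Step 3.** Hydride transfer to an electron-rich, ortho-substituted ketone may be slow and stall before full conversion, and the enantiomeric purity may be lowered by reversibility or by ionisation of the product if the medium turns acidic. The fallback sets out from 7 and returns at 8; it replaces asymmetric catalysis by a resolution. NaBH4 in EtOH gives racemic 1-(7-methoxy-2,2-dimethyl-2H-chromen-6-yl)ethan-1-ol F7. Immobilised lipase B from Candida antarctica with vinyl acetate in toluene should acylate the (R) enantiomer, as is usual for 1-arylethanols, to (1R)-1-(7-methoxy-2,2-dimethyl-2H-chromen-6-yl)ethyl acetate F8. The unreacted (S) alcohol 8 is separated, at the price of at most half of the material.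

**Step 5.** The hindered, basic aryl Grignard reagent may enolise ketone 11 instead of adding to it, and oxygen-to-carbon silyl migration in the arylmetal may occur if the solution is kept warm. The fallback sets out from 10 and returns at 13; it reverses the polarity so that the arene is the electrophile. Bromine–lithium exchange on 10 (n-BuLi, THF, −78 °C) and acylation with 2-chloro-N-methoxy-N-methylacetamide give 2-chloro-1-{4-methyl-2-[tri(propan-2-yl)silyloxy]phenyl}ethan-1-one F9. Chloromethyllithium, generated in the presence of F9 from chloroiodomethane and MeLi·LiBr at −78 °C, adds to the ketone, and a cold quench with AcOH gives 13.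

## Further compounds

F1 | step 7 | (2Z)-3-iodo-2-{4-methyl-2-[tri(propan-2-yl)silyloxy]phenyl}prop-2-en-1-ol | I/C=C(\CO)c1ccc(C)cc1O[Si](C(C)C)(C(C)C)C(C)C
F2 | step 7 | tert-butyl{[(2Z)-3-iodo-2-{4-methyl-2-[tri(propan-2-yl)silyloxy]phenyl}prop-2-en-1-yl]oxy}dimethylsilane | I/C=C(\CO[Si](C)(C)C(C)(C)C)c1ccc(C)cc1O[Si](C(C)C)(C(C)C)C(C)C
F3 | step 7 | tert-butyl{[(2Z)-3-[(1S)-1-(7-methoxy-2,2-dimethyl-2H-chromen-6-yl)ethoxy]-2-{4-methyl-2-[tri(propan-2-yl)silyloxy]phenyl}prop-2-en-1-yl]oxy}dimethylsilane | COc1cc2c(cc1[C@H](C)O/C=C(\CO[Si](C)(C)C(C)(C)C)c1ccc(C)cc1O[Si](C(C)C)(C(C)C)C(C)C)C=CC(C)(C)O2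
F4 | step 6 | 2-{4-methyl-2-[tri(propan-2-yl)silyloxy]phenyl}prop-2-en-1-ol | C=C(CO)c1ccc(C)cc1O[Si](C(C)C)(C(C)C)C(C)C
F5 | step 6 | (2-{4-methyl-2-[tri(propan-2-yl)silyloxy]phenyl}oxiran-2-yl)methanol (racemic) | OCC1(CO1)c1ccc(C)cc1O[Si](C(C)C)(C(C)C)C(C)C
F6 | step 6 | (2-{4-methyl-2-[tri(propan-2-yl)silyloxy]phenyl}oxiran-2-yl)methyl 3-nitrobenzenesulfonate (racemic) | O=S(=O)(OCC1(CO1)c1ccc(C)cc1O[Si](C(C)C)(C(C)C)C(C)C)c1cccc(c1)[N+](=O)[O-]
F7 | step 3 | 1-(7-methoxy-2,2-dimethyl-2H-chromen-6-yl)ethan-1-ol (racemic) | COc1cc2c(cc1C(C)O)C=CC(C)(C)O2
F8 | step 3 | (1R)-1-(7-methoxy-2,2-dimethyl-2H-chromen-6-yl)ethyl acetate | COc1cc2c(cc1[C@@H](C)OC(C)=O)C=CC(C)(C)O2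
F9 | step 5 | 2-chloro-1-{4-methyl-2-[tri(propan-2-yl)silyloxy]phenyl}ethan-1-one | Cc1ccc(C(=O)CCl)c(O[Si](C(C)C)(C(C)C)C(C)C)c1
A1 | alternative 1 | methyl (2E)-3-[(1S)-1-(7-methoxy-2,2-dimethyl-2H-chromen-6-yl)ethoxy]prop-2-enoate | COc1cc2c(cc1[C@H](C)O/C=C/C(=O)OC)C=CC(C)(C)O2
A2 | alternative 1 | methyl (2Z)-2-iodo-3-[(1S)-1-(7-methoxy-2,2-dimethyl-2H-chromen-6-yl)ethoxy]prop-2-enoate | COc1cc2c(cc1[C@H](C)O/C=C(\I)C(=O)OC)C=CC(C)(C)O2
A3 | alternative 1 | 2-{(1E)-3-hydroxy-1-[(1S)-1-(7-methoxy-2,2-dimethyl-2H-chromen-6-yl)ethoxy]prop-1-en-2-yl}-5-methylphenol | COc1cc2c(cc1[C@H](C)O/C=C(/CO)c1ccc(C)cc1O)C=CC(C)(C)O2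
A4 | alternative 2 | 3-[(1S)-1-(7-methoxy-2,2-dimethyl-2H-chromen-6-yl)ethoxy]prop-2-yn-1-ol | COc1cc2c(cc1[C@H](C)OC#CCO)C=CC(C)(C)O2
A5 | alternative 3 | 2-(7-methoxy-2,2-dimethyl-2H-chromen-6-yl)-2-methyl-5-{4-methyl-2-[tri(propan-2-yl)silyloxy]phenyl}-4H-1,3-dioxine | COc1cc2c(cc1C1(C)OCC(=CO1)c1ccc(C)cc1O[Si](C(C)C)(C(C)C)C(C)C)C=CC(C)(C)O2
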